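**Retrosynthetic overview**

1. Ring A is the acylphloroglucinol ring, ring B the benzene ring of the chromanone, ring C its pyranone ring. The last disconnection is at the Ar–CH2–Ar bridge: a C8 Mannich base of the chromanone (ortho-quinone methide precursor) plus the ring A ketone. Each partner has exactly one free ring carbon, so the union is regiospecific.
2. Ring C is disconnected across C2–C3 and C4–C4a: a formal cationic [4+2] between the O-aryl oxocarbenium ion O1=C2Me2 of an aryl isopropenyl ether and ethoxyethyne as a ketene (C3–C4) equivalent, followed by hydrolysis to the C4 ketone.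
3. Enabling feature: O1 lies para to the C6 methyl, so the ring B precursor is mirror-symmetric with two equivalent ortho carbons (future C4a), each activated by O1, the 5-oxygen and the 7-oxygen. C2 is a gem-dimethyl carbon (stable tertiary oxocarbenium, no stereocentre) and C4 is at the ketone level.
4. The phenol with O1 differentiated comes from 2,6-dimethoxytoluene by sterically controlled C–H borylation/oxidation para to the methyl. Ring A comes from 2-methylphloroglucinol by Friedel–Crafts acylation.
5. Ring order: ring B is bought, ring C is closed in step 4, ring A is bought and joined last in step 8.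

Key step: step 4

Remark: the target has no stereocentre (C2 carries two methyl groups), so no stereocontrol is needed; 2-methylphloroglucinol and ethoxyethyne (hexane solution) are treated as purchasable.

**Route**

Step 1
Reactants: 1 2,6-dimethoxytoluene (1,3-dimethoxy-2-methylbenzene)
Product: 3 3,5-dimethoxy-4-methylphenol, via aryl pinacol boronate 2 (not isolated)
Conditions: B2pin2 (1.0 equiv), [Ir(OMe)(cod)]2 (1 mol %), 4,4'-di-tert-butyl-2,2'-bipyridine (2 mol %), THF, 80 °C; then KHSO5 (as 2KHSO5·KHSO4·K2SO4), acetone/H2O, rt, 10 min
Reagents that add atoms: bis(pinacolato)diboron, CC1(C)OB(OC1(C)C)B1OC(C)(C)C(C)(C)O1 (boron group of 2 only); potassium peroxymonosulfate KHSO5, [K+].[O-]S(=O)(=O)OO (phenol oxygen of 3)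
Why: Iridium-catalysed aromatic C–H borylation is sterically controlled and should occur only at the ring carbon para to the methyl group (the one C–H without an ortho substituent), and one-pot peroxymonosulfate oxidation of the C–B bond should then give the phenol (C–H borylation/oxidation).

Step 2
Reactants: 3 3,5-dimethoxy-4-methylphenol
Product: 4 3,5-dimethoxy-4-methylphenyl acetate
Conditions: Ac2O, pyridine, DMAP (cat.), CH2Cl2, 0 °C to rt
Reagents that add atoms: acetic anhydride, CC(=O)OC(C)=O
Why: Standard O-acetylation of a phenol (nucleophilic acyl substitution) installs the ester that serves as the enol ether precursor.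

Step 3
Reactants: 4 3,5-dimethoxy-4-methylphenyl acetate
Product: 5 1,3-dimethoxy-2-methyl-5-(prop-1-en-2-yloxy)benzene (aryl isopropenyl ether)
Conditions: Cp2Ti(μ-CH2)(μ-Cl)AlMe2 (Tebbe reagent, 1.2 equiv), pyridine (cat.), THF/toluene, −40 °C to rt; aq. NaOH quench; filtration through basic Al2O3
Reagents that add atoms: Tebbe reagent Cp2Ti(μ-CH2)(μ-Cl)AlMe2, C[Al](C)C[Ti](Cl)(C1C=CC=C1)C1C=CC=C1 (the CH2 group)
Why: The titanium methylidene should convert the aryl ester carbonyl into the enol ether by [2+2] cycloaddition and cycloreversion (Tebbe methylenation), which is established for aryl acetates and leaves the methyl ethers untouched.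

Step 4
Reactants: 5 1,3-dimethoxy-2-methyl-5-(prop-1-en-2-yloxy)benzene; 6 ethoxyethyne
Product: 9 5,7-dimethoxy-2,2,6-trimethylchroman-4-one, via oxocarbenium triflimide 7 (not isolated), via enol ether 8 (not isolated)
Conditions: HNTf2 (1.05 equiv), CH2Cl2, −78 °C, slow addition of 5; then 6 (1.3 equiv, hexane solution) added slowly, −78 to −40 °C; then H2O/THF, 0 °C; aq. NaHCO3
Reagents that add atoms: water, O (the C4 carbonyl oxygen)
Why: Proposed new method: protonation of 5 gives the O-aryl oxocarbenium ion 7 (a cationic 2-oxadiene C4a=C8a–O1=C2, chromanone numbering), the terminal carbon of ethoxyethyne attacks its C2 (new C2–C3 bond) to give a ketene-oxonium ion at C4, the ortho ring carbon captures that ion (new C4–C4a bond) to give enol ether 8, and aqueous acid hydrolyses 8 to ketone 9. The closest known reaction types are the oxa-Povarov reaction (formal [4+2] of aldehyde-derived O-aryl oxocarbenium ions and alkenes to chromans), the Lewis acid-promoted addition of ynol ethers to acetal-derived oxocarbenium ions, and keteniminium Friedel–Crafts cyclisations; new are the ketone-derived, fully substituted oxocarbenium carbon and the ynol ether as ketene equivalent in this annulation. Ring C closes by a stepwise cationic [4+2] whose ring-forming event is a six-membered Friedel–Crafts attack of C4a on the sp carbon C4 (6-exo-dig with respect to the C4=O+ bond, the C3=C4 bond becoming endocyclic). No stereocentre is formed, since C2 carries two methyl groups. The step needs chemoselectivity for alkyne addition over cationic self-condensation of 5 and for C-arylation over oxygen capture of the ketene-oxonium ion: inverse addition to a full equivalent of acid leaves no free enol ether, every arene in the flask stays cationic (deactivated) until the alkyne has added, the triflimide ion is non-nucleophilic, and C4a is activated by O1 (ortho), the 5-methoxy (ortho) and the 7-methoxy (para) groups. No regiochemical choice arises, because the two ortho carbons of 5 are equivalent by symmetry and O1 was fixed para to the ring methyl in step 1.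

Step 5
Reactants: 9 5,7-dimethoxy-2,2,6-trimethylchroman-4-one
Product: 10 5,7-dihydroxy-2,2,6-trimethylchroman-4-one
Conditions: BBr3 (5 equiv), CH2Cl2, −78 °C to rt; then ice/H2O
Reagents that add atoms: none
Why: Lewis acid cleavage of aryl methyl ethers (BBr3 demethylation) should remove the 5-methyl group first through chelation to the C4 carbonyl and the 7-methyl group on warming, while the vinylogous-ester oxygen O1 is too weakly basic to be activated.

Step 6
Reactants: 10 5,7-dihydroxy-2,2,6-trimethylchroman-4-one
Product: 11 8-[(dimethylamino)methyl]-5,7-dihydroxy-2,2,6-trimethylchroman-4-one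
Conditions: CH2=NMe2+ I− (Eschenmoser's salt, 1.1 equiv), CH2Cl2, rt; aq. NaHCO3
Reagents that add atoms: N,N-dimethylmethyleneiminium iodide, C=[N+](C)C.[I-]
Why: In this phenol Mannich reaction C8 is the only unsubstituted ring carbon and is flanked by the free 7-hydroxyl and O1, so aminomethylation with the preformed iminium ion should occur there and without free formaldehyde.

Step 7
Reactants: 12 2-methylphloroglucinol; 13 2-methylpropanoyl chloride
Product: 14 1-(2,4,6-trihydroxy-3-methylphenyl)-2-methylpropan-1-one
Conditions: AlCl3 (3.5 equiv), PhNO2/CH2Cl2, 0 to 45 °C; aq. HCl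
Reagents that add atoms: none
Why: Friedel–Crafts C-acylation of the highly activated triol (through O-acylation and Fries shift under AlCl3) should occur at one of its two equivalent free ring carbons, and the acyl group then deactivates the ring toward a second acylation.

Step 8
Reactants: 11 8-[(dimethylamino)methyl]-5,7-dihydroxy-2,2,6-trimethylchroman-4-one; 14 1-(2,4,6-trihydroxy-3-methylphenyl)-2-methylpropan-1-one
Product: 15 5,7-dihydroxy-2,2,6-trimethyl-8-{[2,4,6-trihydroxy-3-methyl-5-(2-methylpropanoyl)phenyl]methyl}chroman-4-one (CNP0186856.0)
Conditions: 14 (1.5 equiv), degassed 1,4-dioxane, 100 °C, N2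
Reagents that add atoms: none
Why: Thermal loss of dimethylamine from the ortho-hydroxybenzylamine (assisted by proton transfer from the acidic acylphloroglucinol) should give the ortho-quinone methide across C7/C8, which is C-alkylated in conjugate fashion by the only unsubstituted ring carbon of 14 and then rearomatises (Mannich base/ortho-quinone methide alkylation).

**Compound list**

1 | 2,6-dimethoxytoluene (1,3-dimethoxy-2-methylbenzene) | COc1cccc(OC)c1C | starting material
2 | 2-(3,5-dimethoxy-4-methylphenyl)-4,4,5,5-tetramethyl-1,3,2-dioxaborolane | COc1cc(B2OC(C)(C)C(C)(C)O2)cc(OC)c1C | intermediate (not isolated)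
3 | 3,5-dimethoxy-4-methylphenol | COc1cc(O)cc(OC)c1C | intermediate
4 | 3,5-dimethoxy-4-methylphenyl acetate | COc1cc(OC(C)=O)cc(OC)c1C | intermediate
5 | 1,3-dimethoxy-2-methyl-5-(prop-1-en-2-yloxy)benzene | COc1cc(OC(C)=C)cc(OC)c1C | intermediate
6 | ethoxyethyne | C#COCC | starting material
7 | 2-(3,5-dimethoxy-4-methylphenoxy)propan-2-ylium bis(trifluoromethanesulfonyl)imide | CC(C)=[O+]c1cc(OC)c(C)c(OC)c1.FC(F)(F)S(=O)(=O)[N-]S(=O)(=O)C(F)(F)F | intermediate (not isolated)
8 | 4-ethoxy-5,7-dimethoxy-2,2,6-trimethyl-2H-chromene | CCOC1=CC(C)(C)Oc2cc(OC)c(C)c(OC)c12 | intermediate (not isolated)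
9 | 5,7-dimethoxy-2,2,6-trimethylchroman-4-one | COc1cc2OC(C)(C)CC(=O)c2c(OC)c1C | intermediate
10 | 5,7-dihydroxy-2,2,6-trimethylchroman-4-one | Cc1c(O)cc2OC(C)(C)CC(=O)c2c1O | intermediate
11 | 8-[(dimethylamino)methyl]-5,7-dihydroxy-2,2,6-trimethylchroman-4-one | CN(C)Cc1c(O)c(C)c(O)c2C(=O)CC(C)(C)Oc12 | intermediate
12 | 2-methylphloroglucinol (2-methylbenzene-1,3,5-triol) | Cc1c(O)cc(O)cc1O | starting material
13 | 2-methylpropanoyl chloride | CC(C)C(Cl)=O | starting material
14 | 1-(2,4,6-trihydroxy-3-methylphenyl)-2-methylpropan-1-one | CC(C)C(=O)c1c(O)cc(O)c(C)c1O | intermediate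
15 | 5,7-dihydroxy-2,2,6-trimethyl-8-{[2,4,6-trihydroxy-3-methyl-5-(2-methylpropanoyl)phenyl]methyl}chroman-4-one | Cc1c(O)c(Cc2c(O)c(C)c(O)c3c2OC(C)(C)CC3=O)c(O)c(C(=O)C(C)C)c1O | target

**Summary**

Total step count: 8. Longest linear sequence: 7 (steps 1, 2, 3, 4, 5, 6 and 8); step 7 makes the second fragment.

Steps most likely to fail:

1. Step 4 (proposed new method). The cation could be consumed by cationic oligomerisation with enol ether or ynol ether. The ketene-oxonium ion could be captured at oxygen (four-membered closure and aryloxy shift leading to 3-methylbut-2-enoate esters) instead of at C4a. The superacid could protonate the ynol ether, so that simple ring acetylation competes. Fallback with known chemistry: it sets out from 4. Fries rearrangement (BF3·OEt2, AcOH, 90 °C) should move the acetyl group to the ortho carbon and give 1-(6-hydroxy-2,4-dimethoxy-3-methylphenyl)ethan-1-one F1. Kabbe condensation of F1 with acetone (pyrrolidine, EtOH, reflux; enamine aldol, dehydration and oxa-Michael closure) then comes back to the route at 9.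

2. Step 8. The methylene unit could be transferred reversibly between the two phenols (retro-Mannich exchange and amine-induced disproportionation of the diarylmethane), which would erode the cross-selectivity, and the ortho-quinone methide could self-condense. Fallback: it sets out from 10 and 14 and comes back at 15. The two phenols are condensed directly with formaldehyde (37 % aq. HCHO, dilute aq. KOH, EtOH, 0 °C to rt) with 14 in threefold excess, accepting statistical coupling. The co-formed symmetrical dimer bis[2,4,6-trihydroxy-3-methyl-5-(2-methylpropanoyl)phenyl]methane F2 is removed by chromatography.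

3. Step 5. Cleavage of the hindered 7-methyl ether could be incomplete, or the Lewis acid could open ring C at the tertiary C2–O1 bond, after which re-closure onto the other ortho oxygen would scramble the 6-methyl and 8-methyl series. Fallback: it sets out from 12 and comes back at 10 without protecting groups. Friedel–Crafts acylation/oxa-Michael closure of 12 with 3-methylbut-2-enoic acid (P2O5 in MsOH, 70 °C) should give 10 together with the regioisomer 5,7-dihydroxy-2,2,8-trimethylchroman-4-one F3, from which it is separated by chromatography.

**Further compounds**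

F1 | step 4 | 1-(6-hydroxy-2,4-dimethoxy-3-methylphenyl)ethan-1-one | CC(=O)c1c(O)cc(OC)c(C)c1OC
F2 | step 8 | bis[2,4,6-trihydroxy-3-methyl-5-(2-methylpropanoyl)phenyl]methane | CC(C)C(=O)c1c(O)c(C)c(O)c(Cc2c(O)c(C)c(O)c(C(=O)C(C)C)c2O)c1O
F3 | step 5 | 5,7-dihydroxy-2,2,8-trimethylchroman-4-one | Cc1c(O)cc(O)c2C(=O)CC(C)(C)Oc12
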